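**Plan**

- Retrosynthesis (benzofuran numbering of the target: O1, C2, C3, C3a, C4 to C7, C7a): cut the C5–prenyl bond, then the C7–prenyl bond (both lead back to a benzene ring), then O1–C2 together with C3–C3a (the dihydrofuran), then the aryl–acyl bond.
- Enabling feature: in the dihydrofuran ring, C3 is a CH2 on C3a, the only ring carbon lying between two oxygen-bearing carbons, and C2 carries O1 and a tertiary carbinol. C3, C2 and the carbinol carbon are therefore the CHO, CH and C(CH3) carbons of a 2,3-epoxy aldehyde, and O1 is the phenolic oxygen para to the acyl group.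
- Forward: nerol gives the cis epoxy aldehyde in two steps; 2-methylphloroglucinol is acylated; a one-flask reductive alkylation/epoxide opening joins the two and closes the five-membered ring on the aromatic ring; two prenylations then dearomatise the six-membered ring to the enedione.
- Stereochemistry: the carbinol carbon and C2 come from the Sharpless epoxidation of nerol (C2 by SN2 inversion; the target side chain is the anti-opening product of a cis epoxide, so nerol and not geraniol is needed). C7 comes from ligand-controlled palladium prenylation anti to the C2 substituent, and C5 from attack anti to the C7 prenyl group.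

Key step: step 4

Assumptions: the (R,R) antipode of the diphosphine ligand is taken as matched with the C-2 side chain in step 5 (the (S,S) ligand would be used otherwise, nothing else changed); compounds 5 to 9 are drawn as one tautomer each.

**Route**

Step 1
Reactants: 1 nerol, (2Z)-3,7-dimethylocta-2,6-dien-1-ol
Product: 2 [(2R,3S)-3-methyl-3-(4-methylpent-3-en-1-yl)oxiran-2-yl]methanol
Conditions: Ti(OiPr)4 (5 mol %), D-(−)-diethyl tartrate (6 mol %), anhydrous t-BuOOH, 4 Å molecular sieves, CH2Cl2, −20 °C
Reagents that add atoms: tert-butyl hydroperoxide, CC(C)(C)OO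
Why: Sharpless asymmetric epoxidation is directed by the allylic hydroxyl, so only the 2,3-alkene reacts and the distal alkene is left, the Z geometry is carried into a cis epoxide, and the D-tartrate sets both centres as 2R,3S.

Step 2
Reactants: 2 [(2R,3S)-3-methyl-3-(4-methylpent-3-en-1-yl)oxiran-2-yl]methanol
Product: 3 (2S,3S)-3-methyl-3-(4-methylpent-3-en-1-yl)oxirane-2-carbaldehyde
Conditions: TEMPO (10 mol %), PhI(OAc)2 (1.1 equiv), CH2Cl2, 0 °C to rt; used at once without storage
Reagents that add atoms: none
Why: The oxoammonium (TEMPO) oxidation of a primary alcohol is mild and non-basic, so epoxide, alkene and both stereocentres are untouched (the label at C-2 changes from R to S only because CHO outranks the ring carbon).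

Step 3
Reactants: 4 2-methylbenzene-1,3,5-triol (2-methylphloroglucinol)
Product: 5 2-methyl-1-(2,4,6-trihydroxy-3-methylphenyl)propan-1-one
Conditions: isobutyryl chloride (1.05 equiv), AlCl3 (3.5 equiv), PhNO2, 0 to 60 °C; aqueous HCl work-up
Reagents that add atoms: isobutyryl chloride, CC(C)C(Cl)=O
Why: Friedel–Crafts C-acylation of the electron-rich triol, whose two free ring positions are equivalent and whose product is deactivated toward a second acylation.

Step 4
Reactants: 5 2-methyl-1-(2,4,6-trihydroxy-3-methylphenyl)propan-1-one; 3 (2S,3S)-3-methyl-3-(4-methylpent-3-en-1-yl)oxirane-2-carbaldehyde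
Product: 8 1-[(2S)-4,6-dihydroxy-2-[(2S)-2-hydroxy-6-methylhept-5-en-2-yl]-7-methyl-2,3-dihydro-1-benzofuran-5-yl]-2-methylpropan-1-one, via ortho-quinone methide 6 (not isolated), via epoxy phenol 7 (not isolated)
Conditions: 3 (1.2 equiv), Hantzsch ester (diethyl 2,6-dimethyl-1,4-dihydropyridine-3,5-dicarboxylate, 1.5 equiv), L-proline (20 mol %), CH2Cl2/EtOH, 25 °C, 5 added slowly; then DBU (0.5 equiv), 40 °C, same flask
Reagents that add atoms: none
Why: Proposed new method: proline-catalysed Knoevenagel condensation of the aldehyde of 3 with C-5 of 5 (the only ring carbon that still carries hydrogen, lying between two hydroxyls) should give ortho-quinone methide 6, the Hantzsch ester then delivers hydride to its exocyclic carbon to leave epoxy phenol 7, and DBU finally lets a phenoxide oxygen open the epoxide. The closest known reaction types are the amine-catalysed three-component reductive alkylation of cyclic 1,3-diones with aldehydes and Hantzsch ester and the base-mediated cyclisation of 2-(2,3-epoxyalkyl)phenols to 2-(1-hydroxyalkyl)-2,3-dihydrobenzofurans; new is their union on an acylphloroglucinol with an epoxy aldehyde. The dihydrofuran ring closes 5-exo-tet by O–C bond formation at the secondary epoxide carbon. The new stereocentre C-2 is controlled by SN2 inversion at that epoxide carbon, whose configuration comes from step 1 (2R in 7 becomes 2S in 8), and the carbinol carbon keeps its epoxide configuration, so the cis epoxide from nerol gives exactly the relative configuration of the target side chain. The step needs attack by the oxygen para to the acyl group rather than by an ortho oxygen, exo rather than endo opening, and reduction of 6 faster than its capture by a second molecule of 5: the para oxygen is the most acidic and the only one not held in a hydrogen bond to the ketone and so is the phenoxide present with substoichiometric base, the basic medium directs attack to the less substituted carbon, and excess Hantzsch ester with slow addition of 5 favours reduction. The epoxide C–H cannot form an enamine or let 6 tautomerise to a vinylphenol (either would be an alkylidene-oxirane), so C-2 of 3 keeps its configuration, and no choice among alkenes is needed because the epoxide was made on nerol.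

Step 5
Reactants: 8 1-[(2S)-4,6-dihydroxy-2-[(2S)-2-hydroxy-6-methylhept-5-en-2-yl]-7-methyl-2,3-dihydro-1-benzofuran-5-yl]-2-methylpropan-1-one
Product: 9 (2S,7S)-4-hydroxy-2-[(2S)-2-hydroxy-6-methylhept-5-en-2-yl]-7-methyl-7-(3-methylbut-2-en-1-yl)-5-(2-methylpropanoyl)-2,3-dihydro-1-benzofuran-6(7H)-one
Conditions: prenyl acetate (1.05 equiv), Pd2(dba)3 (2.5 mol %), (R,R)-N,N'-(cyclohexane-1,2-diyl)bis[2-(diphenylphosphanyl)benzamide] (7.5 mol %), K2CO3 (1.2 equiv), THF, 0 °C
Reagents that add atoms: prenyl acetate (3-methylbut-2-en-1-yl acetate), CC(C)=CCOC(C)=O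
Why: Palladium-catalysed asymmetric allylic dearomatisation (Tsuji–Trost type) of the phenoxide should occur at C-7, which is ortho and para to the two hydroxyls and the only ring carbon that can take the electrophile and give a neutral ketone (C-3a is tied up in the enol ether, C-5 carries the conjugated acyl group), while aryl prenyl ethers formed at oxygen re-ionise under zerovalent palladium, the soft nucleophile attacks the unsubstituted allyl terminus (linear prenyl), and the new centre (7S) is set by the chiral ligand acting in the matched sense with approach anti to the C-2 substituent.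

Step 6
Reactants: 9 (2S,7S)-4-hydroxy-2-[(2S)-2-hydroxy-6-methylhept-5-en-2-yl]-7-methyl-7-(3-methylbut-2-en-1-yl)-5-(2-methylpropanoyl)-2,3-dihydro-1-benzofuran-6(7H)-one
Product: 10 (2S,5R,7S)-2-[(2S)-2-hydroxy-6-methylhept-5-en-2-yl]-7-methyl-5,7-bis(3-methylbut-2-en-1-yl)-5-(2-methylpropanoyl)-2,3-dihydro-1-benzofuran-4,6(5H,7H)-dione (CNP0155474.1)
Conditions: prenyl acetate (1.5 equiv), Pd(PPh3)4 (5 mol %), Et3N (1.2 equiv), THF, 0 °C to rt
Reagents that add atoms: prenyl acetate (3-methylbut-2-en-1-yl acetate), CC(C)=CCOC(C)=O
Why: Tsuji–Trost C-allylation of a 2-acyl cyclic 1,3-dione, an acidic soft carbon nucleophile whose only carbon site is C-5 and whose O-prenyl enol ethers are reversible under zerovalent palladium so that the C-alkylated product accumulates, with the new centre (5R) expected from approach of the bulky allylpalladium cation to the flat enolate on the face anti to the C-7 prenyl group, that is syn to the smaller methyl.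

**Compound list**

1 | nerol, (2Z)-3,7-dimethylocta-2,6-dien-1-ol | CC(C)=CCC/C(C)=C\CO | starting material
2 | [(2R,3S)-3-methyl-3-(4-methylpent-3-en-1-yl)oxiran-2-yl]methanol | CC(C)=CCC[C@]1(C)O[C@@H]1CO | intermediate
3 | (2S,3S)-3-methyl-3-(4-methylpent-3-en-1-yl)oxirane-2-carbaldehyde | CC(C)=CCC[C@]1(C)O[C@@H]1C=O | intermediate
4 | 2-methylbenzene-1,3,5-triol (2-methylphloroglucinol) | Cc1c(O)cc(O)cc1O | starting material
5 | 2-methyl-1-(2,4,6-trihydroxy-3-methylphenyl)propan-1-one | CC(C)C(=O)c1c(O)cc(O)c(C)c1O | intermediate
6 | 3,5-dihydroxy-2-methyl-4-(2-methylpropanoyl)-6-{[(2R,3S)-3-methyl-3-(4-methylpent-3-en-1-yl)oxiran-2-yl]methylidene}cyclohexa-2,4-dien-1-one (ortho-quinone methide, alkene geometry not fixed) | CC(C)=CCC[C@]1(C)O[C@@H]1C=C1C(=O)C(C)=C(O)C(C(=O)C(C)C)=C1O | intermediate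
7 | 2-methyl-1-[2,4,6-trihydroxy-3-methyl-5-{[(2R,3S)-3-methyl-3-(4-methylpent-3-en-1-yl)oxiran-2-yl]methyl}phenyl]propan-1-one | CC(C)=CCC[C@]1(C)O[C@@H]1Cc1c(O)c(C)c(O)c(C(=O)C(C)C)c1O | intermediate
8 | 1-[(2S)-4,6-dihydroxy-2-[(2S)-2-hydroxy-6-methylhept-5-en-2-yl]-7-methyl-2,3-dihydro-1-benzofuran-5-yl]-2-methylpropan-1-one | CC(C)=CCC[C@](C)(O)[C@@H]1Cc2c(O1)c(C)c(O)c(C(=O)C(C)C)c2O | intermediate
9 | (2S,7S)-4-hydroxy-2-[(2S)-2-hydroxy-6-methylhept-5-en-2-yl]-7-methyl-7-(3-methylbut-2-en-1-yl)-5-(2-methylpropanoyl)-2,3-dihydro-1-benzofuran-6(7H)-one | CC(C)=CCC[C@](C)(O)[C@@H]1CC2=C(O1)[C@](C)(CC=C(C)C)C(=O)C(C(=O)C(C)C)=C2O | intermediate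
10 | (2S,5R,7S)-2-[(2S)-2-hydroxy-6-methylhept-5-en-2-yl]-7-methyl-5,7-bis(3-methylbut-2-en-1-yl)-5-(2-methylpropanoyl)-2,3-dihydro-1-benzofuran-4,6(5H,7H)-dione | CC(C)=CCC[C@](C)(O)[C@@H]1CC2=C(O1)[C@](C)(CC=C(C)C)C(=O)[C@](CC=C(C)C)(C(=O)C(C)C)C2=O | target

**Step count and risks**

Total step count: 6. Longest linear sequence: 5 (steps 1, 2, 4, 5, 6 from nerol).

Steps most likely to fail:

1. Step 4 (Proposed new method). The quinone methide may be captured by a second molecule of 5 (diarylmethane formation) before hydride transfer, the α-branched epoxy aldehyde may condense sluggishly, and the epoxide may be opened by an ortho oxygen or in the endo sense. Fallback with known chemistry, setting out from 5 and coming back at 8: C-alkylation of the free ring carbon of 5 with neryl bromide (aqueous KOH, 0 °C, the classical C-allylation of acylphloroglucinols) should give 1-[3-[(2Z)-3,7-dimethylocta-2,6-dien-1-yl]-2,4,6-trihydroxy-5-methylphenyl]-2-methylpropan-1-one F1. VO(acac)2 with t-BuOOH in CH2Cl2 should then epoxidise only the proximal Z-alkene, directed by the flanking phenolic hydroxyls (the distal alkene has no directing group), to give 7 together with its mirror image, the enantiomer of epoxy phenol 7 F2. Ring closure, completed with DBU as in step 4, gives 8 together with the enantiomer of dihydrobenzofuran 8 F3; the relative configuration is the same as in the main route because syn epoxidation and anti opening are both stereospecific. Compound 8 is separated from F3 by preparative chromatography on a chiral stationary phase. Absolute control by the reagent is given up in exchange for two precedented reaction types.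

2. Step 5. Facial selectivity at C-7 may be poor (the controlling C-2 substituent is remote and the sense of ligand induction is not secured), and O-prenylation or a second prenylation at C-5 may compete. Fallback, setting out from 8 and coming back at 9: direct alkylative dearomatisation of the phenoxide with prenyl bromide and NaOMe in MeOH at 0 °C (the C-prenylation of a substituted ring carbon known from hop-acid chemistry), relying only on the bias of the C-2 substituent. Compound 9 is then separated by chromatography from its diastereomer, the (2S,7R) epimer of 9 F4.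

3. Step 6. Facial selectivity at C-5 may be low (methyl versus prenyl at C-7 is a modest steric difference), and the hindered tricarbonyl carbon may react slowly so that O-prenyl enol ethers persist. Fallback, setting out from 9 and coming back at 10: asymmetric allylic alkylation with the smaller allyl acetate under Pd2(dba)3 and the matched antipode of the diphosphine ligand of step 5 (catalyst control is best documented for quaternary centres from 2-substituted cyclic β-dicarbonyl compounds) should give the 5-allyl analogue of the target F5. Cross-metathesis with 2-methyl-2-butene and the second-generation Grubbs catalyst RuCl2(=CHPh)(PCy3)(H2IMes) then converts allyl into prenyl, the trisubstituted alkenes already present being inert or exchanging degenerately.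

Further compounds
F1 | step 4 | 1-[3-[(2Z)-3,7-dimethylocta-2,6-dien-1-yl]-2,4,6-trihydroxy-5-methylphenyl]-2-methylpropan-1-one | CC(C)=CCC/C(C)=C\Cc1c(O)c(C)c(O)c(C(=O)C(C)C)c1O
F2 | step 4 | 2-methyl-1-[2,4,6-trihydroxy-3-methyl-5-{[(2S,3R)-3-methyl-3-(4-methylpent-3-en-1-yl)oxiran-2-yl]methyl}phenyl]propan-1-one (enantiomer of 7) | CC(C)=CCC[C@@]1(C)O[C@H]1Cc1c(O)c(C)c(O)c(C(=O)C(C)C)c1O
F3 | step 4 | 1-[(2R)-4,6-dihydroxy-2-[(2R)-2-hydroxy-6-methylhept-5-en-2-yl]-7-methyl-2,3-dihydro-1-benzofuran-5-yl]-2-methylpropan-1-one (enantiomer of 8) | CC(C)=CCC[C@@](C)(O)[C@H]1Cc2c(O1)c(C)c(O)c(C(=O)C(C)C)c2O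
F4 | step 5 | (2S,7R)-4-hydroxy-2-[(2S)-2-hydroxy-6-methylhept-5-en-2-yl]-7-methyl-7-(3-methylbut-2-en-1-yl)-5-(2-methylpropanoyl)-2,3-dihydro-1-benzofuran-6(7H)-one | CC(C)=CCC[C@](C)(O)[C@@H]1CC2=C(O1)[C@@](C)(CC=C(C)C)C(=O)C(C(=O)C(C)C)=C2O
F5 | step 6 | (2S,5R,7S)-2-[(2S)-2-hydroxy-6-methylhept-5-en-2-yl]-7-methyl-7-(3-methylbut-2-en-1-yl)-5-(2-methylpropanoyl)-5-(prop-2-en-1-yl)-2,3-dihydro-1-benzofuran-4,6(5H,7H)-dione | CC(C)=CCC[C@](C)(O)[C@@H]1CC2=C(O1)[C@](C)(CC=C(C)C)C(=O)[C@](CC=C)(C(=O)C(C)C)C2=O
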